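The six-membered carbocycle of colupulone is disconnected at C1–C2 and C3–C4: C2, C3 and the acyl side chain come from an ynol ether, while C1 and C4–C6 come from a 4,4-diprenylcyclobutenone. One pericyclic cascade (4π opening, [2+2], 4π opening, 6π closure) should build the fully substituted ring with all three prenyl groups already in place. The step exploits the quaternary ring carbon C6: its two identical prenyl groups make it achiral and forbid tautomerisation to a phenol, so the annulation must stop at the cyclohexa-2,4-dienone. The precursor is 3-methoxy-2,4,4-triprenylcyclobut-2-en-1-one, made by a ketene–ynol ether [2+2] cycloaddition and paired with a silyl-protected 1-ethoxy-4-methylpent-1-yn-3-ol.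

Key step: step 6

Remark on stereochemistry: colupulone has no stereocentre (C6 bears two identical prenyl groups), so the target is taken as the achiral compound; the carbinol centre brought in with racemic 16 is erased in step 8.

Remark on the protecting groups: the C5 oxygen is carried as a methyl ether, because C5 is shielded by the quaternary C6 and is best unmasked by SN2 attack at the unhindered methyl carbon. The exposed, doubly activated C3 oxygen is carried as an ethyl ether and removed by addition–elimination. The annulation is started with light at 20 °C and finished at 80 °C, which keeps the ethyl ynol ether below its retro-ene threshold. "Prenyl" means 3-methylbut-2-enyl throughout.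

**Step 1**
Reactants: 1 diethyl malonate, 2 prenyl bromide
Product: 3 diethyl 2,2-bis(3-methylbut-2-enyl)malonate
Conditions: NaH (2.3 equiv), 2 (2.3 equiv), THF/DMF, 0 °C → rt
Reagents that add atoms: none
Why: Malonic ester dialkylation: the doubly stabilised enolate is C-alkylated twice by the reactive primary allylic bromide (SN2), which should set the gem-diprenyl quaternary carbon without any C- versus O-alkylation issue.

**Step 2**
Reactants: 3 diethyl 2,2-bis(3-methylbut-2-enyl)malonate
Product: 5 5-methyl-2-(3-methylbut-2-enyl)hex-4-enoic acid, via 2,2-diprenylmalonic acid 4 (not isolated)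
Conditions: KOH, EtOH/H2O, reflux; cold dil. HCl to pH 2; then neat, 160 °C
Reagents that add atoms: potassium hydroxide, [K+].[OH-]
Why: Saponification and thermal decarboxylation of the geminal diacid (malonic ester synthesis) should give the α,α-diprenylacetic acid, the trisubstituted alkenes being inert to hydroxide and to brief cold acidification.

**Step 3**
Reactants: 6 2-chloro-1,1-dimethoxyethane, 2 prenyl bromide
Product: 8 1-methoxy-5-methylhex-4-en-1-yne, via lithium methoxyacetylide 7 (not isolated)
Conditions: Et2NH, n-BuLi (3.1 equiv each), THF, 0 °C; then 2, DMPU, −78 → 0 °C; NaHCO3 work-up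
Reagents that add atoms: none
Why: Lithium diethylamide should convert the chloroacetal by two eliminations (methanol, then HCl) and deprotonation into lithium methoxyacetylide, whose SN2 C-alkylation by the allylic bromide in THF–DMPU gives the methyl ynol ether, a group chosen because it has no β-hydrogen for retro-ene loss and can later be cleaved at the methyl carbon.

**Step 4**
Reactants: 5 5-methyl-2-(3-methylbut-2-enyl)hex-4-enoic acid, 8 1-methoxy-5-methylhex-4-en-1-yne
Product: 11 3-methoxy-2,4,4-tris(3-methylbut-2-enyl)cyclobut-2-en-1-one, via diprenylacetyl chloride 9 (not isolated), via diprenylketene 10 (not isolated)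
Conditions: 1-chloro-N,N,2-trimethylprop-1-en-1-amine (Ghosez reagent, 1.0 equiv per 5), ClCH2CH2Cl, 0 °C → rt; then 8, Et3N, 60 °C
Reagents that add atoms: none
Why: The α-chloroenamine converts the acid into its chloride without liberating HCl, triethylamine dehydrochlorinates it to the dialkylketene, and the ketene–ynol ether [2+2] cycloaddition (alkyne carbon remote from oxygen to the ketene carbonyl carbon) should give the 3-alkoxy-4,4-dialkylcyclobutenone, a known outcome for dialkylketenes and alkoxyalkynes.

**Step 5**
Reactants: 12 ethoxyacetylene, 13 isobutyraldehyde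
Product: 16 racemic tert-butyl[(1-ethoxy-4-methylpent-1-yn-3-yl)oxy]dimethylsilane, via lithium ethoxyacetylide 14 (not isolated), via lithium 1-ethoxy-4-methylpent-1-yn-3-olate 15 (not isolated)
Conditions: n-BuLi, THF, −78 °C; 13; then TBSCl, DMPU, −78 °C → rt; NaHCO3 work-up
Reagents that add atoms: tert-butyldimethylsilyl chloride (TBSCl), CC(C)(C)[Si](C)(C)Cl
Why: 1,2-Addition of the lithium acetylide to the aldehyde followed by in situ O-silylation of the alkoxide should give the protected propargylic ether without ever handling the free, Meyer–Schuster-prone carbinol; the stereocentre forms without control (racemate) and is removed in step 8.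

**Step 6**
Reactants: 11 3-methoxy-2,4,4-tris(3-methylbut-2-enyl)cyclobut-2-en-1-one, 16 racemic tert-butyl[(1-ethoxy-4-methylpent-1-yn-3-yl)oxy]dimethylsilane
Product: 20 racemic 2-[1-(tert-butyldimethylsilyloxy)-2-methylpropyl]-3-ethoxy-5-methoxy-4,6,6-tris(3-methylbut-2-enyl)cyclohexa-2,4-dien-1-one, via vinylketene 17 (not isolated), via 4-vinylcyclobutenone 18 (not isolated), via dienylketene 19 (not isolated)
Conditions: 16 (2.5 equiv), degassed cyclohexane (ca. 1 M), hν (254 nm, quartz), 20 °C; then 80 °C in the dark
Reagents that add atoms: none
Why: Light opens 11 by 4π electrocyclic cleavage of the C(=O)–C(prenyl)2 bond to vinylketene 17, which is trapped at 20 °C by the electron-rich ynol ether 16 in a [2+2] cycloaddition to give 18; 4π opening of 18 (light or 80 °C) gives dienylketene 19, whose 6π electrocyclisation onto the diprenyl-substituted terminus closes the ring. The closest known reaction is the Danheiser benzannulation of cyclobutenones with alkoxyalkynes, here combined with the known thermal closure of dienylketenes to 6,6-disubstituted cyclohexa-2,4-dienones. The six-membered carbocycle is closed by the disrotatory 6π electrocyclisation that forms C1–C6, after C1–C2 and C3–C4 were made in the [2+2] event; no ring stereocentre arises, and the carbinol centre is simply carried in racemic form from 16. Regiochemistry rests on the oxygen polarisation of the alkyne (its carbinol-bearing carbon bonds to the ketene carbonyl carbon, so the side chain lands on C2 and OEt on C3), and the quaternary C6 arrests the cascade at the dienone because no tautomerisation to a phenol is possible. Chemoselectivity over intramolecular [2+2] or hydrogen-shift reactions of the ketenes with a cis-disposed prenyl group is sought by generating 17 at ambient temperature in the presence of excess, concentrated 16, while unproductive ketene rotamers can reclose and re-enter the cascade; the 80 °C finish stays below retro-ene loss of ethylene from the ethyl ynol ether.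

**Step 7**
Reactants: 20 racemic 2-[1-(tert-butyldimethylsilyloxy)-2-methylpropyl]-3-ethoxy-5-methoxy-4,6,6-tris(3-methylbut-2-enyl)cyclohexa-2,4-dien-1-one
Product: 21 racemic 3-ethoxy-2-(1-hydroxy-2-methylpropyl)-5-methoxy-4,6,6-tris(3-methylbut-2-enyl)cyclohexa-2,4-dien-1-one
Conditions: TBAF, THF, 0 °C → rt; pH 7 buffer work-up; used crude
Reagents that add atoms: none
Why: Fluoride-induced desilylation (Si–F bond formation) should free the secondary alcohol under non-acidic conditions that spare the two enol ethers, the prenyl groups and the ionisation-prone carbinol.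

**Step 8**
Reactants: 21 racemic 3-ethoxy-2-(1-hydroxy-2-methylpropyl)-5-methoxy-4,6,6-tris(3-methylbut-2-enyl)cyclohexa-2,4-dien-1-one
Product: 22 3-ethoxy-5-methoxy-2-(2-methylpropanoyl)-4,6,6-tris(3-methylbut-2-enyl)cyclohexa-2,4-dien-1-one
Conditions: Dess–Martin periodinane, pyridine, CH2Cl2, 0 °C → rt
Reagents that add atoms: none
Why: Dess–Martin oxidation, buffered by pyridine, should turn the hindered secondary alcohol into the isobutyryl ketone without acid and thereby erases the only stereocentre.

**Step 9**
Reactants: 22 3-ethoxy-5-methoxy-2-(2-methylpropanoyl)-4,6,6-tris(3-methylbut-2-enyl)cyclohexa-2,4-dien-1-one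
Product: 23 3-hydroxy-5-methoxy-2-(2-methylpropanoyl)-4,6,6-tris(3-methylbut-2-enyl)cyclohexa-2,4-dien-1-one
Conditions: LiOH, THF/H2O, 0 °C → rt, Ar; then cold 1 M HCl to pH 3
Reagents that add atoms: lithium hydroxide, [Li+].[OH-]
Why: Addition–elimination at a vinylogous ester: hydroxide should attack C3, the unhindered β-carbon activated by both the ring and the side-chain carbonyl, and expel ethoxide to give the triketone enolate, while the C5 methyl ether next to the quaternary C6 is left alone.

**Step 10**
Reactants: 23 3-hydroxy-5-methoxy-2-(2-methylpropanoyl)-4,6,6-tris(3-methylbut-2-enyl)cyclohexa-2,4-dien-1-one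
Product: 24 colupulone
Conditions: LiCl (10 equiv), DMSO, 120 °C, Ar; then cold dil. HCl
Reagents that add atoms: none
Why: SN2 O-demethylation of a vinylogous methyl ester by chloride (Krapcho-type dealkylation): attack occurs at the unhindered methyl carbon and expels the stabilised colupulone monoanion, so the congested C5 is never approached and the prenyl groups see no acid.

**Compound list**

1 | diethyl malonate | CCOC(=O)CC(=O)OCC | starting material
2 | prenyl bromide (1-bromo-3-methylbut-2-ene) | CC(C)=CCBr | starting material
3 | diethyl 2,2-bis(3-methylbut-2-enyl)malonate | CCOC(=O)C(CC=C(C)C)(CC=C(C)C)C(=O)OCC | intermediate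
4 | 2,2-bis(3-methylbut-2-enyl)malonic acid | OC(=O)C(CC=C(C)C)(CC=C(C)C)C(=O)O | intermediate
5 | 5-methyl-2-(3-methylbut-2-enyl)hex-4-enoic acid (diprenylacetic acid) | CC(C)=CCC(CC=C(C)C)C(=O)O | intermediate
6 | 2-chloro-1,1-dimethoxyethane (chloroacetaldehyde dimethyl acetal) | COC(CCl)OC | starting material
7 | lithium methoxyacetylide | [Li+].[C-]#COC | intermediate
8 | 1-methoxy-5-methylhex-4-en-1-yne | COC#CCC=C(C)C | intermediate
9 | 5-methyl-2-(3-methylbut-2-enyl)hex-4-enoyl chloride (diprenylacetyl chloride) | CC(C)=CCC(CC=C(C)C)C(=O)Cl | intermediate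
10 | 5-methyl-2-(3-methylbut-2-enyl)hexa-1,4-dien-1-one (diprenylketene) | CC(C)=CCC(CC=C(C)C)=C=O | intermediate
11 | 3-methoxy-2,4,4-tris(3-methylbut-2-enyl)cyclobut-2-en-1-one | O=C1C(CC=C(C)C)=C(OC)C1(CC=C(C)C)CC=C(C)C | intermediate
12 | ethoxyacetylene (ethoxyethyne) | CCOC#C | starting material
13 | isobutyraldehyde (2-methylpropanal) | CC(C)C=O | starting material
14 | lithium ethoxyacetylide | [Li+].[C-]#COCC | intermediate
15 | lithium 1-ethoxy-4-methylpent-1-yn-3-olate (racemic) | [Li+].CCOC#CC([O-])C(C)C | intermediate
16 | racemic tert-butyl[(1-ethoxy-4-methylpent-1-yn-3-yl)oxy]dimethylsilane | CCOC#CC(O[Si](C)(C)C(C)(C)C)C(C)C | intermediate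
17 | 3-methoxy-7-methyl-2,4-bis(3-methylbut-2-enyl)octa-1,3,6-trien-1-one (vinylketene) | O=C=C(CC=C(C)C)C(OC)=C(CC=C(C)C)CC=C(C)C | intermediate
18 | 2-[1-(tert-butyldimethylsilyloxy)-2-methylpropyl]-3-ethoxy-4-[1-methoxy-5-methyl-2-(3-methylbut-2-enyl)hexa-1,4-dienyl]-4-(3-methylbut-2-enyl)cyclobut-2-en-1-one (mixture of diastereomers, each racemic) | O=C1C(C(O[Si](C)(C)C(C)(C)C)C(C)C)=C(OCC)C1(CC=C(C)C)C(OC)=C(CC=C(C)C)CC=C(C)C | intermediate
19 | (3E)-2-[1-(tert-butyldimethylsilyloxy)-2-methylpropyl]-3-ethoxy-5-methoxy-9-methyl-4,6-bis(3-methylbut-2-enyl)deca-1,3,5,8-tetraen-1-one (dienylketene, C2 and C5 cis across C3=C4, racemic) | O=C=C(C(O[Si](C)(C)C(C)(C)C)C(C)C)/C(OCC)=C(CC=C(C)C)\C(OC)=C(CC=C(C)C)CC=C(C)C | intermediate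
20 | racemic 2-[1-(tert-butyldimethylsilyloxy)-2-methylpropyl]-3-ethoxy-5-methoxy-4,6,6-tris(3-methylbut-2-enyl)cyclohexa-2,4-dien-1-one | O=C1C(C(O[Si](C)(C)C(C)(C)C)C(C)C)=C(OCC)C(CC=C(C)C)=C(OC)C1(CC=C(C)C)CC=C(C)C | intermediate
21 | racemic 3-ethoxy-2-(1-hydroxy-2-methylpropyl)-5-methoxy-4,6,6-tris(3-methylbut-2-enyl)cyclohexa-2,4-dien-1-one | O=C1C(C(O)C(C)C)=C(OCC)C(CC=C(C)C)=C(OC)C1(CC=C(C)C)CC=C(C)C | intermediate
22 | 3-ethoxy-5-methoxy-2-(2-methylpropanoyl)-4,6,6-tris(3-methylbut-2-enyl)cyclohexa-2,4-dien-1-one | O=C1C(C(=O)C(C)C)=C(OCC)C(CC=C(C)C)=C(OC)C1(CC=C(C)C)CC=C(C)C | intermediate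
23 | 3-hydroxy-5-methoxy-2-(2-methylpropanoyl)-4,6,6-tris(3-methylbut-2-enyl)cyclohexa-2,4-dien-1-one (5-O-methylcolupulone) | O=C1C(C(=O)C(C)C)=C(O)C(CC=C(C)C)=C(OC)C1(CC=C(C)C)CC=C(C)C | intermediate
24 | colupulone, 3,5-dihydroxy-2-(2-methylpropanoyl)-4,6,6-tris(3-methylbut-2-enyl)cyclohexa-2,4-dien-1-one (achiral) | CC(C)=CCC1=C(O)C(CC=C(C)C)(CC=C(C)C)C(=O)C(C(=O)C(C)C)=C1O | target

**Totals**

Total step count: 10.
Longest linear sequence: 8 steps (steps 1, 2, 4, 6, 7, 8, 9, 10, from diethyl malonate).

**Steps most likely to fail**

Step 6 (key annulation). The photogenerated vinylketene may be diverted before the alkyne adds, by intramolecular [2+2] cycloaddition or hydrogen shift involving the prenyl group that sits cis to the ketene. The hindered, branched ynol ether may also add too slowly, so that the cascade does not reach the dienone. The fallback gives up the annulation and uses the classical base-mediated C-prenylation of an acylphloroglucinol. It sets out from prenyl bromide 2. Phloroglucinol is acylated with isobutyryl chloride and AlCl3 (Friedel–Crafts) to give 2-methyl-1-(2,4,6-trihydroxyphenyl)propan-1-one F1. Treating F1 with three equivalents of 2 and sodium methoxide in methanol at 0 °C should C-alkylate the ring three times, twice at the same carbon. This returns to the route directly at colupulone 24, which would have to be separated from diprenylated and O-alkylated by-products.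

Step 10 (final demethylation). As the product anion forms it can deprotonate remaining 23, which slows the SN2 step. Prolonged heating of the enolised triketone then invites thermal prenyl migration or decomposition. The fallback inverts the order of unmasking and sets out from diether 22, which has no acidic proton. Lithium chloride in DMSO should cleave only the methyl ether (the ethyl group is far slower in SN2) and give, after acidification, 3-ethoxy-5-hydroxy-2-(2-methylpropanoyl)-4,6,6-tris(3-methylbut-2-enyl)cyclohexa-2,4-dien-1-one F2. Its unhindered, doubly activated C3 ethyl ether should then hydrolyse in dilute aqueous acid in THF at room temperature, returning to the route at 24.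

Step 3 (methyl ynol ether). Prenyl bromide may be consumed by N- and O-alkylation of the diethylamine and lithium methoxide present in the pot, or may react in the SN2′ sense. The volatile, acid-sensitive ynol ether may also be lost on isolation. The fallback makes the acetylide by the dichlorovinyl ether route and sets out from prenyl bromide 2. Trichloroethylene and sodium methoxide give (E)-1,2-dichloro-1-methoxyethene F3. Two equivalents of n-butyllithium (elimination of HCl, then chlorine–lithium exchange) convert F3 into lithium methoxyacetylide 7, free of amine and methoxide. Alkylation of 7 with 2 in THF–DMPU then returns to the route at 8.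

**Further compounds**

F1 | step 6 | 2-methyl-1-(2,4,6-trihydroxyphenyl)propan-1-one (phlorisobutyrophenone) | CC(C)C(=O)c1c(O)cc(O)cc1O
F2 | step 10 | 3-ethoxy-5-hydroxy-2-(2-methylpropanoyl)-4,6,6-tris(3-methylbut-2-enyl)cyclohexa-2,4-dien-1-one | O=C1C(C(=O)C(C)C)=C(OCC)C(CC=C(C)C)=C(O)C1(CC=C(C)C)CC=C(C)C
F3 | step 3 | (E)-1,2-dichloro-1-methoxyethene | Cl/C=C(/Cl)OC
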